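## Retrosynthetic overview

1. The strategy rests on the tetrasubstituted C7=C11 double bond. It is exocyclic to the ten-membered carbocycle (C1–C10) and endocyclic in the five-membered lactone (O–C6–C7=C11–C12). An intramolecular Horner–Wadsworth–Emmons disconnection of this bond leaves a C7 ring ketone whose C6 oxygen carries the C11–C13 phosphonoacyl unit.
2. A C7 ketone flanked by C6–H and the 4,5-oxirane is base-labile. A metalated C7 thioacetal cannot be generated beside an aldehyde, and it would expel its β-oxygen at C6. C7 is therefore carried as a 1,1-disubstituted alkene (C7=CH2) and unmasked by Lemieux–Johnson cleavage one step before the olefination.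
3. The carbocycle is closed at C7–C8 by a Nozaki–Hiyama–Kishi reaction of a C7 2-iodo-1-alkene with the C8 aldehyde. C8 is then fixed by oxidation and CBS reduction, and acylated.
4. In the open chain, a Sonogashira coupling makes C1–C2 and a Lindlar reduction gives Z-C2=C3. Two Sharpless epoxidations set C4/C5 and C1/C10, and a Felkin–Anh Grignard addition sets C6.
5. The rings form in the order 4,5-oxirane, 1,10-oxirane, ten-membered carbocycle, butenolide. The C13 PMB ether is then exchanged for acetate and C14 is desilylated.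

Key step: step 22

Remark on numbering: the germacrane locants of the target are used for all intermediates. C1–C10 are the ring, C11–C13 the lactone side, C14 the hydroxymethyl carbon and C15 the methyl carbon. CIP letters are those of the compound named, so they can change with the substituents while the spatial arrangement stays the same.
Assumption: every compound marked "starting material" in the list is taken as a catalogue item.

## Route

Step 1
Reactants: 1 (Z)-3-methylpent-2-en-4-yn-1-ol
Product: 2 [(2S,3R)-3-ethynyl-3-methyloxiran-2-yl]methanol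
Conditions: Ti(OiPr)4 (10 mol %), L-(+)-DIPT (13 mol %), t-BuOOH, 4 Å MS, CH2Cl2, −20 °C
Reagents that add atoms: tert-butyl hydroperoxide CC(C)(C)OO
Why: Sharpless asymmetric epoxidation of a nerol-type Z-trisubstituted allylic alcohol with the L-(+)-tartrate should give the (2S,3R)-oxirane, which sets C4 (R) and C5 (S) and keeps C3 and C6 cis on the oxirane.

Step 2
Reactants: 2 [(2S,3R)-3-ethynyl-3-methyloxiran-2-yl]methanol
Product: 3 (2R,3R)-3-ethynyl-3-methyloxirane-2-carbaldehyde
Conditions: TEMPO (10 mol %), PhI(OAc)2, CH2Cl2, 0 °C → rt; solution used directly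
Reagents that add atoms: none
Why: The oxoammonium (TEMPO/PhI(OAc)2) oxidation stops at the aldehyde under nearly neutral conditions, and C5 cannot epimerise readily because it is an oxirane carbon.

Step 3
Reactants: 3 (2R,3R)-3-ethynyl-3-methyloxirane-2-carbaldehyde; 4 (1-bromovinyl)trimethylsilane
Product: 6 (1R)-1-[(2S,3R)-3-ethynyl-3-methyloxiran-2-yl]-2-(trimethylsilyl)prop-2-en-1-ol, via silylvinyl Grignard reagent 5 (not isolated)
Conditions: 4, Mg, THF, reflux; then 3, THF, −78 °C; then H2O
Reagents that add atoms: none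
Why: In this Grignard addition under polar Felkin–Anh control the nucleophile attacks anti to the C5–O bond and past C5–H, which should give the erythro epoxy alcohol (C6 as in the target); at −78 °C carbonyl addition outruns deprotonation of the alkyne.

Step 4
Reactants: 6 (1R)-1-[(2S,3R)-3-ethynyl-3-methyloxiran-2-yl]-2-(trimethylsilyl)prop-2-en-1-ol
Product: 7 triethylsilyl ether of 6 (C6-OTES)
Conditions: Et3SiCl, imidazole, CH2Cl2, 0 °C
Reagents that add atoms: chlorotriethylsilane CC[Si](Cl)(CC)CC
Why: Silylation under mild amine conditions masks the C6 allylic alcohol, so that it cannot direct the second epoxidation and the alkoxide cannot undergo Payne migration.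

Step 5
Reactants: 8 prop-2-yn-1-ol; 9 allylmagnesium bromide
Product: 11 (2Z)-2-(iodomethylidene)pent-4-en-1-ol, via cyclic alkenylmagnesium alkoxide 10 (not isolated)
Conditions: 9 (2.5 equiv), CuI (10 mol %), Et2O, 0 °C → rt; then I2, −40 °C → rt; then H2O
Reagents that add atoms: iodine II
Why: Copper-catalysed anti-carbomagnesiation of the propargylic alkoxide puts allyl on the inner carbon (C10) and magnesium on C1 in a five-membered chelate, so iodinolysis with retention places iodine cis to the C14 hydroxymethyl group.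

Step 6
Reactants: 7 triethylsilyl ether of 6; 11 (2Z)-2-(iodomethylidene)pent-4-en-1-ol
Product: 12 (2Z)-2-allyl-5-{(2R,3S)-2-methyl-3-[(1R)-1-(triethylsilyloxy)-2-(trimethylsilyl)prop-2-enyl]oxiran-2-yl}pent-2-en-4-yn-1-ol
Conditions: PdCl2(PPh3)2 (3 mol %), CuI (6 mol %), iPr2NH, THF, rt
Reagents that add atoms: none
Why: The Sonogashira coupling forms C1–C2 with retention of the alkene geometry (C2 cis to C14); oxidative addition into the vinyl iodide is faster than any reaction of zerovalent palladium with the alkynyl oxirane.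

Step 7
Reactants: 12 (Z)-enynol
Product: 13 bis-epoxy alkynol (1R,4R,5S,6R,10S) with free C14-OH
Conditions: Ti(OiPr)4 (20 mol %), L-(+)-DIPT (26 mol %), t-BuOOH, 4 Å MS, CH2Cl2, −20 °C
Reagents that add atoms: tert-butyl hydroperoxide CC(C)(C)OO
Why: Sharpless asymmetric epoxidation touches only the alkene of the free allylic alcohol, and under reagent control by the L-(+)-tartrate it should set C10 (S) and C1 (R), with C2 and C9 trans on the oxirane.

Step 8
Reactants: 13 bis-epoxy alkynol
Product: 14 C14 tert-butyldimethylsilyl ether of 13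
Conditions: t-BuMe2SiCl, imidazole, DMF, 0 °C → rt
Reagents that add atoms: tert-butylchlorodimethylsilane CC(C)(C)[Si](C)(C)Cl
Why: Standard silylation of the primary alcohol gives a neopentyl-type TBS ether that outlasts the TES ether and is kept until the last step.

Step 9
Reactants: 14 C14 TBS ether
Product: 15 terminal 1,2-diol of 14 (carbinol epimers at C8)
Conditions: OsO4 (2 mol %), NMO, acetone/H2O, 0 °C
Reagents that add atoms: 4-methylmorpholine N-oxide C[N+]1([O-])CCOCC1; water O
Why: Upjohn dihydroxylation should pick the unhindered monosubstituted allyl alkene over the encumbered vinylsilane and leave the alkyne alone; the new carbinol centre is lost again in step 12.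

Step 10
Reactants: 15 terminal 1,2-diol
Product: 16 (2Z)-alkene of 15
Conditions: H2 (1 atm), Pd/CaCO3 poisoned with Pb(OAc)2, quinoline, EtOAc, rt
Reagents that add atoms: none
Why: Lindlar semihydrogenation adds hydrogen syn to the alkyne and gives the Z-C2=C3 alkene, a conversion well known for alkynyl oxiranes; no monosubstituted alkene or vinyl halide is present at this stage.

Step 11
Reactants: 16 (2Z)-alkene diol
Product: 17 C7 2-iodo-1-alkene (SiMe3 replaced by iodine)
Conditions: N-iodosuccinimide, MeCN, 0 °C → rt, dark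
Reagents that add atoms: N-iodosuccinimide O=C1CCC(=O)N1I
Why: ipso-Iododesilylation of a 2-silyl-1-alkene with NIS in acetonitrile is a neutral route to 2-iodo-1-alkenes, and the C2=C3 alkene is deactivated and shielded by its two oxirane neighbours.

Step 12
Reactants: 17 iodoalkene diol
Product: 18 C8 aldehyde (7,8-seco chain with C7 iodoalkene)
Conditions: NaIO4, THF/pH 7 buffer, 0 °C; used crude
Reagents that add atoms: none
Why: Malaprade glycol cleavage releases the β,γ-epoxy aldehyde at neutral pH just before use, which avoids its base-induced isomerisation.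

Step 13
Reactants: 18 C8 aldehyde
Product: 19 ten-membered 7-methylene-8-ol (C8 epimers; 1R,4R,5S,6S,10S)
Conditions: CrCl2 (10 equiv), NiCl2 (2 mol %), DMSO/THF 3:1, rt, slow addition to 1 mM; then H2O
Reagents that add atoms: none
Why: In this Nozaki–Hiyama–Kishi macrocyclisation zerovalent nickel inserts into the vinylic carbon–iodine bond and transmetalation gives a trivalent vinylchromium species that adds irreversibly and only to the aldehyde; the Z-alkene and the cis-oxirane fold the chain for closure, and any C8 epimer mixture is erased in step 14.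

Step 14
Reactants: 19 ten-membered 7-methylene-8-ol
Product: 20 ten-membered 7-methylene-8-ketone
Conditions: Dess–Martin periodinane, CH2Cl2, 0 °C
Reagents that add atoms: none
Why: Dess–Martin oxidation converts both C8 epimers into one enone without base, so the β,γ-oxirane at C10 is not opened.

Step 15
Reactants: 20 ten-membered 7-methylene-8-ketone
Product: 21 (8S)-7-methylene-8-ol (1R,4R,5S,6S,8S,10S)
Conditions: (R)-2-methyl-CBS-oxazaborolidine (30 mol %), catecholborane, toluene, −78 °C
Reagents that add atoms: none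
Why: In the Corey–Bakshi–Shibata reduction the (R)-oxazaborolidine binds the ketone with the branched alkenyl side (C7) as the large group and C9H2 as the small group, and should deliver hydride 1,2 to give the (8S)-alcohol under reagent control.

Step 16
Reactants: 21 (8S)-7-methylene-8-ol; 22 (R)-2-methylbutanoic acid
Product: 23 C8 (R)-2-methylbutanoate of 21
Conditions: DCC, DMAP (10 mol %), CH2Cl2, 0 °C
Reagents that add atoms: none
Why: Steglich esterification acylates C8–OH with retention, and the low temperature with little DMAP keeps the α-stereocentre of the acid intact.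

Step 17
Reactants: 23 C8 ester
Product: 24 C6 alcohol (TES removed and TBS kept)
Conditions: HF·pyridine, excess pyridine, THF, 0 °C
Reagents that add atoms: none
Why: In buffered fluoride desilylation the secondary allylic TES ether is cleaved much faster than the neopentyl-type primary TBS ether, and the medium is too weakly acidic to open the oxiranes.

Step 18
Reactants: 25 triethyl phosphonoacetate; 26 4-methoxybenzyl alcohol
Product: 28 ethyl 2-(diethoxyphosphoryl)-3-[(4-methoxybenzyl)oxy]propanoate, via ethyl 2-(diethoxyphosphoryl)acrylate 27 (not isolated)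
Conditions: (CH2O)n, piperidine (10 mol %), 26 as solvent, 80 °C
Reagents that add atoms: paraformaldehyde (as formaldehyde) C=O
Why: Knoevenagel condensation with formaldehyde gives the phosphonoacrylate, which takes up the alcohol solvent by oxa-Michael addition, as is known for the same sequence run in methanol.

Step 19
Reactants: 28 ethyl 2-(diethoxyphosphoryl)-3-[(4-methoxybenzyl)oxy]propanoate
Product: 29 2-(diethoxyphosphoryl)-3-[(4-methoxybenzyl)oxy]propanoic acid
Conditions: LiOH (1.05 equiv), THF/H2O, 0 °C; then 1 M HCl to pH 3, 0 °C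
Reagents that add atoms: lithium hydroxide [Li+].[OH-]
Why: Saponification cleaves the carboxylic ethyl ester much faster than the phosphonate ethyl esters, and the low temperature limits retro-oxa-Michael loss of the PMB-oxide.

Step 20
Reactants: 24 C6 alcohol; 29 2-(diethoxyphosphoryl)-3-[(4-methoxybenzyl)oxy]propanoic acid
Product: 30 C6 phosphonoacyl ester with C7=CH2 (both C11 epimers)
Conditions: DCC, DMAP (10 mol %), CH2Cl2, 0 °C
Reagents that add atoms: none
Why: Steglich esterification loads the C11–C13 unit while C7 is still an alkene, so no free α-hydroxy ketone next to the 4,5-oxirane has to be handled.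

Step 21
Reactants: 30 C6 phosphonoacyl ester with C7=CH2
Product: 32 ten-membered 6-(phosphonoacyloxy)-7-ketone (1R,4R,5S,6R,8S,10S), via C7 glycol 31 (not isolated)
Conditions: OsO4 (5 mol %), NaIO4, 2,6-lutidine, dioxane/H2O, 0 °C → rt
Reagents that add atoms: sodium periodate [Na+].[O-]I(=O)(=O)=O; water O
Why: Lemieux–Johnson cleavage should take the peripheral 1,1-disubstituted C7=CH2 in preference to the cis-disubstituted C2=C3, which lies between two oxirane carbons (one of them fully substituted); the glycol is cut in situ before acyl migration can start.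

Step 22
Reactants: 32 ten-membered 6-(phosphonoacyloxy)-7-ketone
Product: 33 butenolide with C13-OPMB and C14-OTBS (1R,4R,5S,6S,8S,10S)
Conditions: LiCl (5 equiv), iPr2NEt (3 equiv), MeCN, 0 °C
Reagents that add atoms: none
Why: Under Masamune–Roush conditions LiCl and iPr2NEt remove the doubly activated C11–H of the phosphonoacyl ester, the lithium-chelated carbanion adds to the C7 ketone, and the oxaphosphetane collapses with loss of diethyl phosphate to give C7=C11. The closest known reaction type is the intramolecular Horner–Wadsworth–Emmons synthesis of butenolides from α-(dialkylphosphonoacyloxy) ketones. The lactone ring O–C6–C7–C11–C12 closes by a 5-exo-trig addition, and the ring allows only the endocyclic cis alkene, so both C11 epimers of 32 converge on 33. No stereocentre is created; C6 and C8 only have to be preserved. The step needs deprotonation at C11 rather than at C6–H or C8–H, and addition faster than β-loss of the C13 PMB-oxide; the large acidity gap, the activated α,α'-diacyloxy ketone and the five-atom proximity should secure both. The reaction is quenched at 0 °C as soon as 32 is consumed, because C6–H of 33 is vinylogously acidic and sits next to the 4,5-oxirane.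

Step 23
Reactants: 33 butenolide with C13-OPMB and C14-OTBS
Product: 34 C13 alcohol (C14-OTBS kept)
Conditions: DDQ, CH2Cl2/pH 7 buffer, 0 °C
Reagents that add atoms: none
Why: Oxidative PMB cleavage by DDQ proceeds by hydride abstraction from the electron-rich benzylic position and leaves the electron-poor alkenes, oxiranes, esters and the silyl ether untouched.

Step 24
Reactants: 34 C13 alcohol
Product: 35 C13 acetate (C14-OTBS kept)
Conditions: Ac2O, pyridine, CH2Cl2, 0 °C
Reagents that add atoms: acetic anhydride CC(=O)OC(C)=O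
Why: Acetylation of the only free hydroxyl under weak amine base is too mild to deprotonate C6–H of the butenolide.

Step 25
Reactants: 35 C13 acetate
Product: 36 target CNP0108300.1 (1R,4R,5S,6S,8S,10S; 2'R; 2Z)
Conditions: HF·pyridine, pyridine, THF, 0 °C → rt
Reagents that add atoms: none
Why: Buffered fluoride desilylation frees C14–OH without the basic conditions that would cause Payne migration, acyl transfer or opening of the oxiranes.

## Compound list

1 | (Z)-3-methylpent-2-en-4-yn-1-ol | C#C/C(C)=C\CO | starting material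
2 | [(2S,3R)-3-ethynyl-3-methyloxiran-2-yl]methanol | C#C[C@@]1(C)O[C@H]1CO | intermediate
3 | (2R,3R)-3-ethynyl-3-methyloxirane-2-carbaldehyde | C#C[C@@]1(C)O[C@H]1C=O | intermediate
4 | (1-bromovinyl)trimethylsilane | C=C(Br)[Si](C)(C)C | starting material
5 | [1-(trimethylsilyl)vinyl]magnesium bromide (not isolated) | C=C([Mg]Br)[Si](C)(C)C | intermediate
6 | (1R)-1-[(2S,3R)-3-ethynyl-3-methyloxiran-2-yl]-2-(trimethylsilyl)prop-2-en-1-ol | C#C[C@@]1(C)O[C@H]1[C@@H](O)C(=C)[Si](C)(C)C | intermediate
7 | triethylsilyl ether of 6 | C#C[C@@]1(C)O[C@H]1[C@@H](O[Si](CC)(CC)CC)C(=C)[Si](C)(C)C | intermediate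
8 | prop-2-yn-1-ol | C#CCO | starting material
9 | allylmagnesium bromide | C=CC[Mg]Br | starting material
10 | cyclic alkenylmagnesium alkoxide, 4-allyl-2,5-dihydro-1,2-oxamagnesole (not isolated) | C=CCC1=C[Mg]OC1 | intermediate
11 | (2Z)-2-(iodomethylidene)pent-4-en-1-ol | C=CC/C(CO)=C/I | intermediate
12 | (2Z)-2-allyl-5-{(2R,3S)-2-methyl-3-[(1R)-1-(triethylsilyloxy)-2-(trimethylsilyl)prop-2-enyl]oxiran-2-yl}pent-2-en-4-yn-1-ol | C=CC/C(CO)=C/C#C[C@@]1(C)O[C@H]1[C@@H](O[Si](CC)(CC)CC)C(=C)[Si](C)(C)C | intermediate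
13 | bis-epoxy alkynol (1R,4R,5S,6R,10S): 1,10- and 4,5-oxiranes, C2≡C3, free C14-OH, C6-OTES, C7(=CH2)SiMe3, allyl on C10 | C=CC[C@@]1(CO)O[C@@H]1C#C[C@@]2(C)O[C@H]2[C@@H](O[Si](CC)(CC)CC)C(=C)[Si](C)(C)C | intermediate
14 | C14 TBS ether of 13 | C=CC[C@@]1(CO[Si](C)(C)C(C)(C)C)O[C@@H]1C#C[C@@]2(C)O[C@H]2[C@@H](O[Si](CC)(CC)CC)C(=C)[Si](C)(C)C | intermediate
15 | terminal 1,2-diol of 14 (carbinol epimers) | OCC(O)C[C@@]1(CO[Si](C)(C)C(C)(C)C)O[C@@H]1C#C[C@@]2(C)O[C@H]2[C@@H](O[Si](CC)(CC)CC)C(=C)[Si](C)(C)C | intermediate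
16 | (2Z)-alkene of 15 | OCC(O)C[C@@]1(CO[Si](C)(C)C(C)(C)C)O[C@@H]1/C=C\[C@@]2(C)O[C@H]2[C@@H](O[Si](CC)(CC)CC)C(=C)[Si](C)(C)C | intermediate
17 | C7 2-iodo-1-alkene diol | OCC(O)C[C@@]1(CO[Si](C)(C)C(C)(C)C)O[C@@H]1/C=C\[C@@]2(C)O[C@H]2[C@@H](O[Si](CC)(CC)CC)C(=C)I | intermediate
18 | C8 aldehyde, 7,8-seco chain (1R,4R,5S,6R,10S) | O=CC[C@@]1(CO[Si](C)(C)C(C)(C)C)O[C@@H]1/C=C\[C@@]2(C)O[C@H]2[C@@H](O[Si](CC)(CC)CC)C(=C)I | intermediate
19 | ten-membered 7-methylene-8-ol (C8 epimers) | OC1C[C@@]2(CO[Si](C)(C)C(C)(C)C)O[C@@H]2/C=C\[C@@]2(C)O[C@H]2[C@@H](O[Si](CC)(CC)CC)C1=C | intermediate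
20 | ten-membered 7-methylene-8-ketone | O=C1C[C@@]2(CO[Si](C)(C)C(C)(C)C)O[C@@H]2/C=C\[C@@]2(C)O[C@H]2[C@@H](O[Si](CC)(CC)CC)C1=C | intermediate
21 | (8S)-7-methylene-8-ol (1R,4R,5S,6S,8S,10S) | O[C@H]1C[C@@]2(CO[Si](C)(C)C(C)(C)C)O[C@@H]2/C=C\[C@@]2(C)O[C@H]2[C@@H](O[Si](CC)(CC)CC)C1=C | intermediate
22 | (R)-2-methylbutanoic acid | CC[C@@H](C)C(=O)O | starting material
23 | C8 (R)-2-methylbutanoate, C6-OTES, C7=CH2 | CC[C@@H](C)C(=O)O[C@H]1C[C@@]2(CO[Si](C)(C)C(C)(C)C)O[C@@H]2/C=C\[C@@]2(C)O[C@H]2[C@@H](O[Si](CC)(CC)CC)C1=C | intermediate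
24 | C6 alcohol, C8 ester, C7=CH2 | CC[C@@H](C)C(=O)O[C@H]1C[C@@]2(CO[Si](C)(C)C(C)(C)C)O[C@@H]2/C=C\[C@@]2(C)O[C@H]2[C@@H](O)C1=C | intermediate
25 | triethyl phosphonoacetate | CCOC(=O)CP(=O)(OCC)OCC | starting material
26 | 4-methoxybenzyl alcohol | COc1ccc(CO)cc1 | starting material
27 | ethyl 2-(diethoxyphosphoryl)acrylate (not isolated) | C=C(C(=O)OCC)P(=O)(OCC)OCC | intermediate
28 | ethyl 2-(diethoxyphosphoryl)-3-[(4-methoxybenzyl)oxy]propanoate | CCOC(=O)C(COCc1ccc(OC)cc1)P(=O)(OCC)OCC | intermediate
29 | 2-(diethoxyphosphoryl)-3-[(4-methoxybenzyl)oxy]propanoic acid | OC(=O)C(COCc1ccc(OC)cc1)P(=O)(OCC)OCC | intermediate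
30 | C6 phosphonoacyl ester with C7=CH2 (C11 epimers) | CC[C@@H](C)C(=O)O[C@H]1C[C@@]2(CO[Si](C)(C)C(C)(C)C)O[C@@H]2/C=C\[C@@]2(C)O[C@H]2[C@@H](OC(=O)C(COCc3ccc(OC)cc3)P(=O)(OCC)OCC)C1=C | intermediate
31 | C7 glycol of 30 (not isolated) | CC[C@@H](C)C(=O)O[C@H]1C[C@@]2(CO[Si](C)(C)C(C)(C)C)O[C@@H]2/C=C\[C@@]2(C)O[C@H]2[C@@H](OC(=O)C(COCc3ccc(OC)cc3)P(=O)(OCC)OCC)C1(O)CO | intermediate
32 | ten-membered 6-(phosphonoacyloxy)-7-ketone, key-step precursor | CC[C@@H](C)C(=O)O[C@H]1C[C@@]2(CO[Si](C)(C)C(C)(C)C)O[C@@H]2/C=C\[C@@]2(C)O[C@H]2[C@@H](OC(=O)C(COCc3ccc(OC)cc3)P(=O)(OCC)OCC)C1=O | intermediate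
33 | butenolide with C13-OPMB and C14-OTBS, key-step product | CC[C@@H](C)C(=O)O[C@H]1C[C@@]2(CO[Si](C)(C)C(C)(C)C)O[C@@H]2/C=C\[C@@]2(C)O[C@H]2[C@H]2OC(=O)C(COCc3ccc(OC)cc3)=C12 | intermediate
34 | C13 alcohol, C14-OTBS | CC[C@@H](C)C(=O)O[C@H]1C[C@@]2(CO[Si](C)(C)C(C)(C)C)O[C@@H]2/C=C\[C@@]2(C)O[C@H]2[C@H]2OC(=O)C(CO)=C12 | intermediate
35 | C13 acetate, C14-OTBS | CC[C@@H](C)C(=O)O[C@H]1C[C@@]2(CO[Si](C)(C)C(C)(C)C)O[C@@H]2/C=C\[C@@]2(C)O[C@H]2[C@H]2OC(=O)C(COC(C)=O)=C12 | intermediate
36 | CNP0108300.1 | CC[C@@H](C)C(=O)O[C@H]1C[C@@]2(CO)O[C@@H]2/C=C\[C@@]2(C)O[C@H]2[C@H]2OC(=O)C(COC(C)=O)=C12 | target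

## Step count and weak points

Total step count: 25.
Longest linear sequence: 22 steps (1–4, 6–17, 20–25).

**Step 13, ring closure.** The closure may lose to oligomerisation, to reductive opening of the two vinyl oxiranes by divalent chromium, or to β-elimination of the β,γ-epoxy aldehyde before it is trapped.

The fallback closes the ring by acylation instead of carbonyl addition. It sets out from 18. Pinnick oxidation (NaClO2, NaH2PO4, 2-methyl-2-butene) gives the C8 carboxylic acid F1. Coupling with MeNHOMe·HCl (EDC, iPr2NEt) gives the C8 Weinreb amide F2. Iodine–lithium exchange with t-BuLi (2 equiv, THF/Et2O/pentane, −100 °C, high dilution) makes the C7 vinyllithium, which attacks the amide within the molecule in a Parham-type cyclisation. The chelated adduct collapses on work-up to enone 20, where the route is rejoined; steps 13 and 14 drop out.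

**Step 22, key olefination.** The phosphonate carbanion may expel the C13 PMB-oxide. The amine may also deprotonate C6–H of 32 or of 33, which opens the 4,5-oxirane.

The fallback forms the same C7–C11 bond without base, by zinc enolate addition followed by dehydration. It sets out from 24.
- Alcohol 26 is added to methyl 2-bromoacrylate (cat. KOt-Bu, THF, 0 °C) to give methyl 2-bromo-3-[(4-methoxybenzyl)oxy]propanoate F3.
- LiOH gives 2-bromo-3-[(4-methoxybenzyl)oxy]propanoic acid F4.
- Steglich esterification of 24 with F4 gives the C6 bromoacyl ester F5.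
- Lemieux–Johnson cleavage gives the 7-keto bromoacyl ester F6.
- Activated Zn (THF, 0 °C) triggers an intramolecular Reformatsky addition to give the C7 β-hydroxy lactone F7.
- Dehydration with Martin sulfurane (CH2Cl2, 0 °C) returns to 33.

**Step 21, unmasking of C7.** Osmylation may not distinguish well enough between C7=CH2 and C2=C3. The transient glycol may also suffer acyl migration from O6 or O8.

The fallback uses hydroxyl-directed osmylation before the phosphonoacyl group is loaded. It sets out from 24. Stoichiometric OsO4·TMEDA (CH2Cl2, −78 °C) is steered by hydrogen bonding to the free C6–OH and should attack only the neighbouring methylene, giving the 6,7,7a-triol F8. One equivalent of Pb(OAc)4 (CH2Cl2, −20 °C) should cut the primary–tertiary glycol first and give the 6-hydroxy-7-ketone F9. Immediate Steglich esterification with 29 leads back to 32.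

## Further compounds

F1 | step 13 | C8 carboxylic acid of the 7,8-seco chain | OC(=O)C[C@@]1(CO[Si](C)(C)C(C)(C)C)O[C@@H]1/C=C\[C@@]2(C)O[C@H]2[C@@H](O[Si](CC)(CC)CC)C(=C)I
F2 | step 13 | C8 Weinreb amide of the 7,8-seco chain | CON(C)C(=O)C[C@@]1(CO[Si](C)(C)C(C)(C)C)O[C@@H]1/C=C\[C@@]2(C)O[C@H]2[C@@H](O[Si](CC)(CC)CC)C(=C)I
F3 | step 22 | methyl 2-bromo-3-[(4-methoxybenzyl)oxy]propanoate | COC(=O)C(Br)COCc1ccc(OC)cc1
F4 | step 22 | 2-bromo-3-[(4-methoxybenzyl)oxy]propanoic acid | OC(=O)C(Br)COCc1ccc(OC)cc1
F5 | step 22 | C6 bromoacyl ester with C7=CH2 | CC[C@@H](C)C(=O)O[C@H]1C[C@@]2(CO[Si](C)(C)C(C)(C)C)O[C@@H]2/C=C\[C@@]2(C)O[C@H]2[C@@H](OC(=O)C(Br)COCc3ccc(OC)cc3)C1=C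
F6 | step 22 | 7-keto bromoacyl ester | CC[C@@H](C)C(=O)O[C@H]1C[C@@]2(CO[Si](C)(C)C(C)(C)C)O[C@@H]2/C=C\[C@@]2(C)O[C@H]2[C@@H](OC(=O)C(Br)COCc3ccc(OC)cc3)C1=O
F7 | step 22 | C7 β-hydroxy lactone | CC[C@@H](C)C(=O)O[C@H]1C[C@@]2(CO[Si](C)(C)C(C)(C)C)O[C@@H]2/C=C\[C@@]2(C)O[C@H]2[C@H]2OC(=O)C(COCc3ccc(OC)cc3)C12O
F8 | step 21 | 6,7,7a-triol | CC[C@@H](C)C(=O)O[C@H]1C[C@@]2(CO[Si](C)(C)C(C)(C)C)O[C@@H]2/C=C\[C@@]2(C)O[C@H]2[C@@H](O)C1(O)CO
F9 | step 21 | 6-hydroxy-7-ketone | CC[C@@H](C)C(=O)O[C@H]1C[C@@]2(CO[Si](C)(C)C(C)(C)C)O[C@@H]2/C=C\[C@@]2(C)O[C@H]2[C@@H](O)C1=O
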